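**Strategy.** Ring B is cut into two three-carbon pieces. The feature used is the run of oxygen-bearing carbons C8 and C8a next to C4a in ring B: with C4 as a pendant ester, these atoms are the C4–C1 chain of methyl 4-methoxyacetoacetate. The remaining ring atoms C7 (H), C6 (arylpropyl) and C5 (prenyl) are a 2-substituted 3-oxoaldehyde. A TiCl4-mediated formal [3+3] cyclocondensation joins the bis(silyl) dienol ether to a silyloxymethylene prenyl ketone that already carries silyl-protected ring A. It forms C8–C7 and C4a–C5 and gives the fully substituted ring B salicylate in one operation. The ester later becomes C4 of the chroman.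

Key step: step 13

Remark: Ar denotes 2,4-bis(tert-butyldimethylsilyloxy)-5-(2-methylbut-3-en-2-yl)phenyl and TBS denotes tert-butyldimethylsilyl. Compounds 1, 3, 6, 11, 17 and 23 are taken as purchased. The geometries of 4, 14, 15, 16, 18 and 19 are erased later, so mixtures are carried on.

**Step 1**
Reactants: 1 4-(benzyloxy)-2-hydroxybenzaldehyde
Product: 2 4-(benzyloxy)-2-(tert-butyldimethylsilyloxy)benzaldehyde
Conditions: TBSCl, imidazole, DMF, 0 °C → rt
Reagents that add atoms: tert-butyldimethylsilyl chloride, CC(C)(C)[Si](C)(C)Cl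
Why: Imidazole-promoted O-silylation of the only free phenol; the aldehyde and benzyl ether are inert.

**Step 2**
Reactants: 2 4-(benzyloxy)-2-(tert-butyldimethylsilyloxy)benzaldehyde; 3 (4-ethoxy-4-oxobutyl)triphenylphosphonium bromide
Product: 4 ethyl 5-[4-(benzyloxy)-2-(tert-butyldimethylsilyloxy)phenyl]pent-4-enoate (Z expected as major isomer)
Conditions: NaN(SiMe3)2, THF, −78 °C → rt
Reagents that add atoms: none
Why: Wittig olefination with a non-stabilised ylide adds the four remaining chain carbons; the alkene geometry does not matter because the bond is saturated in step 3.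

**Step 3**
Reactants: 4 ethyl 5-[4-(benzyloxy)-2-(tert-butyldimethylsilyloxy)phenyl]pent-4-enoate
Product: 5 ethyl 5-[2-(tert-butyldimethylsilyloxy)-4-hydroxyphenyl]pentanoate
Conditions: H2 (1 atm), Pd/C, EtOAc, rt
Reagents that add atoms: none
Why: Catalytic hydrogenation saturates the styrene and hydrogenolyses the benzyl ether in one operation, deliberately before any prenyl-type alkene is in the molecule; the aryl silyl ether and ester survive in EtOAc.

**Step 4**
Reactants: 5 ethyl 5-[2-(tert-butyldimethylsilyloxy)-4-hydroxyphenyl]pentanoate; 6 3-methylbut-2-en-1-ol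
Product: 7 ethyl 5-[2-(tert-butyldimethylsilyloxy)-4-(3-methylbut-2-enyloxy)phenyl]pentanoate
Conditions: PPh3, DIAD, THF, 0 °C → rt
Reagents that add atoms: none
Why: Mitsunobu etherification of the phenol with a primary allylic alcohol is neutral, so no free phenoxide is present to shuffle the silyl group between the two ring oxygens.

**Step 5**
Reactants: 7 ethyl 5-[2-(tert-butyldimethylsilyloxy)-4-(3-methylbut-2-enyloxy)phenyl]pentanoate
Product: 8 ethyl 5-[2-(tert-butyldimethylsilyloxy)-4-hydroxy-5-(2-methylbut-3-en-2-yl)phenyl]pentanoate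
Conditions: PhNEt2, 190 °C, sealed tube, Ar
Reagents that add atoms: none
Why: The aromatic Claisen rearrangement turns the prenyl ether into the 1,1-dimethylallyl group by allylic inversion; of the two ortho positions, C3 is flanked by the bulky silyloxy group, so the tertiary carbon should go to C5, and the amine solvent suppresses acid-induced cyclisation of the product.

**Step 6**
Reactants: 8 ethyl 5-[2-(tert-butyldimethylsilyloxy)-4-hydroxy-5-(2-methylbut-3-en-2-yl)phenyl]pentanoate
Product: 9 ethyl 5-Ar-pentanoate, i.e. ethyl 5-[2,4-bis(tert-butyldimethylsilyloxy)-5-(2-methylbut-3-en-2-yl)phenyl]pentanoate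
Conditions: TBSOTf, 2,6-lutidine, CH2Cl2, 0 °C
Reagents that add atoms: tert-butyldimethylsilyl trifluoromethanesulfonate, CC(C)(C)[Si](C)(C)OS(=O)(=O)C(F)(F)F
Why: The silyl triflate silylates the hindered phenol beside the quaternary carbon under buffered conditions, which masks the ortho-hydroxy/1,1-dimethylallyl pair against later acid.

**Step 7**
Reactants: 9 ethyl 5-Ar-pentanoate
Product: 10 5-Ar-pentanal
Conditions: i-Bu2AlH (1.1 equiv), CH2Cl2, −78 °C; MeOH, aq. KNa tartrate
Reagents that add atoms: none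
Why: Partial ester reduction stops at the aluminium hemiacetal at −78 °C and releases the aldehyde on work-up; silyl ethers and the isolated vinyl group are untouched.

**Step 8**
Reactants: 11 4-methylpent-3-enoic acid
Product: 12 4-methylpent-3-enoyl chloride
Conditions: (COCl)2, DMF (cat.), CH2Cl2, 0 °C → rt
Reagents that add atoms: oxalyl chloride, O=C(Cl)C(=O)Cl
Why: Acid chloride formation through the chloroiminium salt from DMF runs cold and without base, and the volatile by-products are removed in vacuo, so the trisubstituted alkene should stay in the β,γ-position.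

**Step 9**
Reactants: 10 5-Ar-pentanal; 12 4-methylpent-3-enoyl chloride
Product: 15 2-(3-Ar-propyl)-1-hydroxy-6-methylhepta-1,5-dien-3-one (enol form of the 2-formyl ketone), via morpholine enamine 13 (not isolated), via aminomethylene ketone 14 (not isolated)
Conditions: morpholine, 4 Å MS, CH2Cl2, rt; then 12, Et3N, −20 → 0 °C; then 1 M HCl, THF, 0 °C
Reagents that add atoms: water, O
Why: Stork enamine C-acylation of the aldehyde enamine followed by acid hydrolysis of the resulting vinylogous amide gives the 2-alkyl-3-oxoaldehyde; the vinylogous amide (and then the enolised dicarbonyl) keeps the methylene between carbonyl and alkene weakly acidic, so the double bond should not move into conjugation.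

**Step 10**
Reactants: 15 2-(3-Ar-propyl)-1-hydroxy-6-methylhepta-1,5-dien-3-one
Product: 16 2-(3-Ar-propyl)-6-methyl-1-(trimethylsilyloxy)hepta-1,5-dien-3-one (E/Z mixture, used crude)
Conditions: TMSCl, Et3N, CH2Cl2, 0 °C → rt
Reagents that add atoms: chlorotrimethylsilane, C[Si](C)(C)Cl
Why: O-silylation of the acidic enol at the aldehyde-derived oxygen gives the 3-silyloxy-2-en-1-one; the enolate formed with Et3N does not allow deconjugation chemistry at the far methylene.

**Step 11**
Reactants: 17 methyl 4-methoxyacetoacetate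
Product: 18 methyl 4-methoxy-3-(trimethylsilyloxy)but-2-enoate
Conditions: TMSCl, Et3N, toluene, rt
Reagents that add atoms: chlorotrimethylsilane, C[Si](C)(C)Cl
Why: Standard O-silylation of the β-keto ester enol.

**Step 12**
Reactants: 18 methyl 4-methoxy-3-(trimethylsilyloxy)but-2-enoate
Product: 19 1,4-dimethoxy-1,3-bis(trimethylsilyloxy)buta-1,3-diene
Conditions: LiN(i-Pr)2, THF, −78 °C; TMSCl, −78 °C → rt
Reagents that add atoms: chlorotrimethylsilane, C[Si](C)(C)Cl
Why: Deprotonation at the ester α-carbon and O-silylation of the ester enolate converts the β-silyloxy enoate into the bis(silyl) dienol ether, the established route to such dienes.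

**Step 13**
Reactants: 16 2-(3-Ar-propyl)-6-methyl-1-(trimethylsilyloxy)hepta-1,5-dien-3-one; 19 1,4-dimethoxy-1,3-bis(trimethylsilyloxy)buta-1,3-diene
Product: 20 methyl 2-hydroxy-3-methoxy-6-(3-methylbut-2-enyl)-5-(3-Ar-propyl)benzoate
Conditions: TiCl4 (1.1 equiv), 2,6-di-tert-butyl-4-methylpyridine (0.5 equiv), CH2Cl2, −78 → 0 °C; aq. NaHCO3
Reagents that add atoms: none
Why: TiCl4 activates the vinylogous silyl ester 16, and the methoxy-bearing terminal carbon of 19 (future C8) adds in a vinylogous Mukaiyama manner to the silyloxymethylene carbon (future C7) with loss of the silyloxy group, forming C8–C7. The silyl ketene acetal carbon that remains (future C4a) then attacks the ketone carbon (C5) in a 6-(enolexo)-exo-trig Mukaiyama aldol closure that forms C4a–C5 and ring B, and loss of the titanium-bound oxygen plus enolisation aromatises the ring. The closest known reaction type is the Lewis acid mediated formal [3+3] cyclocondensation of 1,3-bis(silyloxy)-1,3-dienes, 4-alkoxy dienes included, with 3-silyloxy-2-en-1-ones to give salicylates. No stereocentre is created and the geometries of both enol ethers vanish in the arene. The step needs one regiochemistry, terminal diene carbon to aldehyde-level carbon; the diene's terminal carbon is its most nucleophilic site and the unhindered silyloxymethylene carbon of 16 is far more electrophilic than its α-branched ketone. Low temperature and the hindered pyridine are there to keep the β,γ-unsaturated ketone from conjugating and to shield the prenyl, 1,1-dimethylallyl and aryl silyl ether groups from HCl.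

**Step 14**
Reactants: 20 methyl 2-hydroxy-3-methoxy-6-(3-methylbut-2-enyl)-5-(3-Ar-propyl)benzoate
Product: 21 2-(hydroxymethyl)-6-methoxy-3-(3-methylbut-2-enyl)-4-(3-Ar-propyl)phenol
Conditions: i-Bu2AlH (4 equiv), CH2Cl2, −78 → 0 °C; aq. KNa tartrate
Reagents that add atoms: none
Why: Hydride reduction of the salicylate ester to the benzylic alcohol; aryl silyl ethers and unactivated alkenes do not react with i-Bu2AlH at these temperatures.

**Step 15**
Reactants: 21 2-(hydroxymethyl)-6-methoxy-3-(3-methylbut-2-enyl)-4-(3-Ar-propyl)phenol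
Product: 22 tert-butyl 2-(hydroxymethyl)-6-methoxy-3-(3-methylbut-2-enyl)-4-(3-Ar-propyl)phenyl carbonate
Conditions: Boc2O (1.05 equiv), i-Pr2NEt, DMAP (cat.), CH2Cl2, −20 → 0 °C
Reagents that add atoms: di-tert-butyl dicarbonate, CC(C)(C)OC(=O)OC(=O)OC(C)(C)C
Why: DMAP-catalysed carbonate formation favours the more acidic phenol over the primary alcohol, and any benzylic mono-carbonate formed would feed the same quinone methide in step 16.

**Step 16**
Reactants: 22 tert-butyl 2-(hydroxymethyl)-6-methoxy-3-(3-methylbut-2-enyl)-4-(3-Ar-propyl)phenyl carbonate; 23 2-methylallylmagnesium chloride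
Product: 25 2-methoxy-6-(3-methylbut-3-enyl)-5-(3-methylbut-2-enyl)-4-(3-Ar-propyl)phenol, via ortho-quinone methide 24 (not isolated)
Conditions: 23 (3.5 equiv), THF, −78 °C → rt; aq. NH4Cl
Reagents that add atoms: none
Why: Anionic ortho-quinone methide generation: the magnesium alkoxide takes the Boc group from the phenol oxygen, the phenoxide expels tert-butyl carbonate, and a further equivalent of the Grignard reagent adds 1,4 to the exocyclic methylene, restoring the arene.

**Step 17**
Reactants: 25 2-methoxy-6-(3-methylbut-3-enyl)-5-(3-methylbut-2-enyl)-4-(3-Ar-propyl)phenol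
Product: 26 8-methoxy-2,2-dimethyl-5-(3-methylbut-2-enyl)-6-(3-Ar-propyl)chroman
Conditions: Amberlyst 15, CH2Cl2, rt
Reagents that add atoms: none
Why: Acid-catalysed Markovnikov hydroalkoxylation: the 1,1-disubstituted alkene gives a tertiary cation that the neighbouring phenol traps in a six-membered closure. The prenyl group has no adjacent nucleophile, the vinyl group would need a secondary cation, and both ring A oxygens are silylated.

**Step 18**
Reactants: 26 8-methoxy-2,2-dimethyl-5-(3-methylbut-2-enyl)-6-(3-Ar-propyl)chroman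
Product: 27 4-{3-[8-methoxy-2,2-dimethyl-5-(3-methylbut-2-enyl)chroman-6-yl]propyl}-6-(2-methylbut-3-en-2-yl)benzene-1,3-diol
Conditions: Bu4NF, THF, 0 °C; aq. NH4Cl
Reagents that add atoms: none
Why: Fluoride cleaves both aryl silyl ethers through the strong Si–F bond under conditions that leave the alkenes, chroman and methyl ether alone.

**Step 19**
Reactants: 27 4-{3-[8-methoxy-2,2-dimethyl-5-(3-methylbut-2-enyl)chroman-6-yl]propyl}-6-(2-methylbut-3-en-2-yl)benzene-1,3-diol
Product: 28 kazinol D, 4-{3-[8-hydroxy-2,2-dimethyl-5-(3-methylbut-2-enyl)chroman-6-yl]propyl}-6-(2-methylbut-3-en-2-yl)benzene-1,3-diol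
Conditions: NaSEt (excess), DMF, 120 °C, Ar; dilute HCl
Reagents that add atoms: none
Why: SN2 demethylation of the aryl methyl ether by ethanethiolate in a dipolar aprotic solvent; the tertiary alkyl–oxygen bond of the chroman cannot react this way, and the isolated alkenes are inert to thiolate under argon.

**Compound list**

1 | 4-(benzyloxy)-2-hydroxybenzaldehyde | O=Cc1ccc(OCc2ccccc2)cc1O | starting material
2 | 4-(benzyloxy)-2-(tert-butyldimethylsilyloxy)benzaldehyde | O=Cc1ccc(OCc2ccccc2)cc1O[Si](C)(C)C(C)(C)C | intermediate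
3 | (4-ethoxy-4-oxobutyl)triphenylphosphonium bromide | CCOC(=O)CCC[P+](c1ccccc1)(c1ccccc1)c1ccccc1.[Br-] | starting material
4 | ethyl (Z)-5-[4-(benzyloxy)-2-(tert-butyldimethylsilyloxy)phenyl]pent-4-enoate | CCOC(=O)CC/C=C\c1ccc(OCc2ccccc2)cc1O[Si](C)(C)C(C)(C)C | intermediate
5 | ethyl 5-[2-(tert-butyldimethylsilyloxy)-4-hydroxyphenyl]pentanoate | CCOC(=O)CCCCc1ccc(O)cc1O[Si](C)(C)C(C)(C)C | intermediate
6 | 3-methylbut-2-en-1-ol | CC(C)=CCO | starting material
7 | ethyl 5-[2-(tert-butyldimethylsilyloxy)-4-(3-methylbut-2-enyloxy)phenyl]pentanoate | CCOC(=O)CCCCc1ccc(OCC=C(C)C)cc1O[Si](C)(C)C(C)(C)C | intermediate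
8 | ethyl 5-[2-(tert-butyldimethylsilyloxy)-4-hydroxy-5-(2-methylbut-3-en-2-yl)phenyl]pentanoate | CCOC(=O)CCCCc1cc(C(C)(C)C=C)c(O)cc1O[Si](C)(C)C(C)(C)C | intermediate
9 | ethyl 5-[2,4-bis(tert-butyldimethylsilyloxy)-5-(2-methylbut-3-en-2-yl)phenyl]pentanoate | CCOC(=O)CCCCc1cc(C(C)(C)C=C)c(O[Si](C)(C)C(C)(C)C)cc1O[Si](C)(C)C(C)(C)C | intermediate
10 | 5-[2,4-bis(tert-butyldimethylsilyloxy)-5-(2-methylbut-3-en-2-yl)phenyl]pentanal | O=CCCCCc1cc(C(C)(C)C=C)c(O[Si](C)(C)C(C)(C)C)cc1O[Si](C)(C)C(C)(C)C | intermediate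
11 | 4-methylpent-3-enoic acid | CC(C)=CCC(=O)O | starting material
12 | 4-methylpent-3-enoyl chloride | CC(C)=CCC(=O)Cl | intermediate
13 | 4-[(E)-5-Ar-pent-1-enyl]morpholine (not isolated) | C(/C=C/N1CCOCC1)CCc1cc(C(C)(C)C=C)c(O[Si](C)(C)C(C)(C)C)cc1O[Si](C)(C)C(C)(C)C | intermediate
14 | 2-(3-Ar-propyl)-6-methyl-1-(morpholin-4-yl)hepta-1,5-dien-3-one (not isolated, geometry undefined) | O=C(CC=C(C)C)C(=CN1CCOCC1)CCCc1cc(C(C)(C)C=C)c(O[Si](C)(C)C(C)(C)C)cc1O[Si](C)(C)C(C)(C)C | intermediate
15 | 2-(3-Ar-propyl)-1-hydroxy-6-methylhepta-1,5-dien-3-one (enol of the 2-formyl ketone) | OC=C(CCCc1cc(C(C)(C)C=C)c(O[Si](C)(C)C(C)(C)C)cc1O[Si](C)(C)C(C)(C)C)C(=O)CC=C(C)C | intermediate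
16 | 2-(3-Ar-propyl)-6-methyl-1-(trimethylsilyloxy)hepta-1,5-dien-3-one (E/Z mixture) | C[Si](C)(C)OC=C(CCCc1cc(C(C)(C)C=C)c(O[Si](C)(C)C(C)(C)C)cc1O[Si](C)(C)C(C)(C)C)C(=O)CC=C(C)C | intermediate
17 | methyl 4-methoxyacetoacetate | COCC(=O)CC(=O)OC | starting material
18 | methyl 4-methoxy-3-(trimethylsilyloxy)but-2-enoate | COCC(O[Si](C)(C)C)=CC(=O)OC | intermediate
19 | 1,4-dimethoxy-1,3-bis(trimethylsilyloxy)buta-1,3-diene (geometry undefined) | COC=C(O[Si](C)(C)C)C=C(OC)O[Si](C)(C)C | intermediate
20 | methyl 2-hydroxy-3-methoxy-6-(3-methylbut-2-enyl)-5-(3-Ar-propyl)benzoate | COC(=O)c1c(O)c(OC)cc(CCCc2cc(C(C)(C)C=C)c(O[Si](C)(C)C(C)(C)C)cc2O[Si](C)(C)C(C)(C)C)c1CC=C(C)C | intermediate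
21 | 2-(hydroxymethyl)-6-methoxy-3-(3-methylbut-2-enyl)-4-(3-Ar-propyl)phenol | OCc1c(O)c(OC)cc(CCCc2cc(C(C)(C)C=C)c(O[Si](C)(C)C(C)(C)C)cc2O[Si](C)(C)C(C)(C)C)c1CC=C(C)C | intermediate
22 | tert-butyl 2-(hydroxymethyl)-6-methoxy-3-(3-methylbut-2-enyl)-4-(3-Ar-propyl)phenyl carbonate | OCc1c(OC(=O)OC(C)(C)C)c(OC)cc(CCCc2cc(C(C)(C)C=C)c(O[Si](C)(C)C(C)(C)C)cc2O[Si](C)(C)C(C)(C)C)c1CC=C(C)C | intermediate
23 | 2-methylallylmagnesium chloride | CC(=C)C[Mg]Cl | starting material
24 | 2-methoxy-6-methylidene-5-(3-methylbut-2-enyl)-4-(3-Ar-propyl)cyclohexa-2,4-dien-1-one (ortho-quinone methide, not isolated) | C=C1C(=O)C(OC)=CC(CCCc2cc(C(C)(C)C=C)c(O[Si](C)(C)C(C)(C)C)cc2O[Si](C)(C)C(C)(C)C)=C1CC=C(C)C | intermediate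
25 | 2-methoxy-6-(3-methylbut-3-enyl)-5-(3-methylbut-2-enyl)-4-(3-Ar-propyl)phenol | C=C(C)CCc1c(O)c(OC)cc(CCCc2cc(C(C)(C)C=C)c(O[Si](C)(C)C(C)(C)C)cc2O[Si](C)(C)C(C)(C)C)c1CC=C(C)C | intermediate
26 | 8-methoxy-2,2-dimethyl-5-(3-methylbut-2-enyl)-6-(3-Ar-propyl)chroman | COc1cc(CCCc2cc(C(C)(C)C=C)c(O[Si](C)(C)C(C)(C)C)cc2O[Si](C)(C)C(C)(C)C)c(CC=C(C)C)c2CCC(C)(C)Oc12 | intermediate
27 | 4-{3-[8-methoxy-2,2-dimethyl-5-(3-methylbut-2-enyl)chroman-6-yl]propyl}-6-(2-methylbut-3-en-2-yl)benzene-1,3-diol | COc1cc(CCCc2cc(C(C)(C)C=C)c(O)cc2O)c(CC=C(C)C)c2CCC(C)(C)Oc12 | intermediate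
28 | kazinol D | C=CC(C)(C)c1cc(CCCc2cc(O)c3c(c2CC=C(C)C)CCC(C)(C)O3)c(O)cc1O | target

**Totals.** Total steps: 19. Longest linear sequence: 16 steps (1–7, 9, 10, 13–19).

**Steps most likely to fail**

1. Step 13. The ring closure or aromatisation may stall at the low temperature that the alkenes demand. The β,γ-double bond may migrate or take up HCl, or the silyl enol ether may hydrolyse before it reacts.
   Fallback (anionic, two-stage, same two bonds): set out from 14, isolated by omitting the acid hydrolysis of step 9, and from 17. The dianion of 17 (NaH, then n-BuLi, THF, −78 → 0 °C) should add through its methoxy-bearing terminal carbon to the aminomethylene carbon of 14 and expel morpholide. This gives the open-chain methyl 4-methoxy-10-methyl-3,7-dioxo-6-(3-Ar-propyl)undeca-5,9-dienoate F1. Mild acid (AcOH, or catalytic TsOH in CH2Cl2) should then close and dehydrate F1 by intramolecular aldol condensation to 20, where the route is rejoined.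

2. Step 9. Ketene formation from the acid chloride may divert material into cycloadducts or oligomers. Acylation may occur on nitrogen instead of carbon, the double bond may slip into conjugation, or the formyl group may be lost by retro-Claisen cleavage during hydrolysis.
   Fallback (aza-enolate acylation): set out from 10 and 12. Aldehyde 10 and Me2NNH2 give 5-Ar-pentanal N,N-dimethylhydrazone F2. Acid chloride 12 and MeONHMe·HCl/pyridine give N-methoxy-N,4-dimethylpent-3-enamide F3. Deprotonation of F2 with LiN(i-Pr)2 (2 equiv, THF, −78 °C) and acylation with F3 should give 2-(3-Ar-propyl)-6-methyl-3-oxohept-5-enal N,N-dimethylhydrazone F4. Hydrolysis with aqueous oxalic acid or buffered CuCl2 returns 15.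

3. Step 5. The allyl unit may migrate partly to C3 or be lost as isoprene at 190 °C. The product phenol may also react further by abnormal Claisen rearrangement or cyclisation onto the new alkene.
   Fallback (position fixed by halogenation, group delivered by cross-coupling): set out from 5. NBS in CH2Cl2 at −20 °C should brominate ortho to the free hydroxyl at the open C5 position and give ethyl 5-[5-bromo-2-(tert-butyldimethylsilyloxy)-4-hydroxyphenyl]pentanoate F5. TBSCl/imidazole then gives ethyl 5-[5-bromo-2,4-bis(tert-butyldimethylsilyloxy)phenyl]pentanoate F6. A ligand-controlled γ-selective Suzuki–Miyaura coupling with 3-methylbut-2-enylboronic acid pinacol ester (Pd(OAc)2, bulky dialkylbiarylphosphine, K3PO4, THF–H2O) installs the 1,1-dimethylallyl group and returns 9.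

**Further compounds**

F1 | step 13 | methyl 4-methoxy-10-methyl-3,7-dioxo-6-(3-Ar-propyl)undeca-5,9-dienoate | COC(=O)CC(=O)C(OC)C=C(CCCc1cc(C(C)(C)C=C)c(O[Si](C)(C)C(C)(C)C)cc1O[Si](C)(C)C(C)(C)C)C(=O)CC=C(C)C
F2 | step 9 | 5-Ar-pentanal N,N-dimethylhydrazone | CN(C)/N=C/CCCCc1cc(C(C)(C)C=C)c(O[Si](C)(C)C(C)(C)C)cc1O[Si](C)(C)C(C)(C)C
F3 | step 9 | N-methoxy-N,4-dimethylpent-3-enamide | CON(C)C(=O)CC=C(C)C
F4 | step 9 | 2-(3-Ar-propyl)-6-methyl-3-oxohept-5-enal N,N-dimethylhydrazone | CN(C)N=CC(CCCc1cc(C(C)(C)C=C)c(O[Si](C)(C)C(C)(C)C)cc1O[Si](C)(C)C(C)(C)C)C(=O)CC=C(C)C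
F5 | step 5 | ethyl 5-[5-bromo-2-(tert-butyldimethylsilyloxy)-4-hydroxyphenyl]pentanoate | CCOC(=O)CCCCc1cc(Br)c(O)cc1O[Si](C)(C)C(C)(C)C
F6 | step 5 | ethyl 5-[5-bromo-2,4-bis(tert-butyldimethylsilyloxy)phenyl]pentanoate | CCOC(=O)CCCCc1cc(Br)c(O[Si](C)(C)C(C)(C)C)cc1O[Si](C)(C)C(C)(C)C
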